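| flask | free monomer | pre-initiator | temperature | remark | time |
|---|---|---|---|---|---|
| Tuesday's | 1 mM | 5 µM | 25 °C | the very flask that is asked about, followed so far |  |
| Wednesday's | 1 mM | 7.5 µM | 25 °C | run made earlier |  |
| flask | 1.0 mM | 5.0 µM | 25 °C |  | 3.0 h |

- Tuesday's (time / min: monomer in chains / %, free monomer / %): 15.0: 93.4, 0.3; 25.0: 90.3, 0.3; 40.0: 83.1, 0.5; 60.0: 75.5, 0; 120: 58.8, 0; 180: 42.9, 0.5
- Wednesday's (time / min: monomer in chains / %, free monomer / %): 0.667: 18.2, 82.6; 2.00: 90.6, 8.5; 4.00: 98.6, 0.1; 5.00: 98.2, 0; 8.00: 96.3, 0.3; 10.0: 95.7, 0.2

(standard deviation of a reading: 0.5 percentage points)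

- alder: change nothing and wait 1.5 h more
- elm: at 3.0 h raise the temperature by 10 K, then wait 1.5 h
- ash: at 3.0 h add pre-initiator, 100% of the amount charged, then wait 1.5 h
- maple: at 3.0 h take out 90% of the monomer in chains then present, then wait 1.5 h

- monomer in chains, in percent of the free monomer first charged, at 3.0 h
- which option adds most monomer in chains ("none" when 2 percentage points or less is all one gets) (alder / elm / ash / maple / none)
- monomer in chains present, with what was taken out counted in, in percent of the free monomer first charged, after alder
- monomer in chains present, with what was taken out counted in, in percent of the free monomer first charged, after ash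

- what is taken out of monomer in chains is counted as made
- on the list of suspects stand: monomer in chains -> over-reaction product; pre-initiator -> initiator; free monomer + living end -> monomer in chains + living end; free monomer + initiator -> living end + monomer in chains
- the earlier runs do not show what temperature does; that part of a forecast is a guess
- additions bring no volume worth counting

Early on, free monomer had already left the picture: in Tuesday's flask it read 0.3% at 15.0 min and stayed within one scatter of zero up to 0.5% at 180 min. So I wrote the balance of free monomer, the limiting reagent of chain making: monomer in chains had no income worth counting, and its readings fell. From 93.4% at 15.0 min to 42.9% at 180 min the logarithm dropped at 0.00472 min⁻¹. I folded this rate and the time into the decay number θ, rate of loss times time elapsed, which counts the lifetimes of a chain gone by: 0.849 at 3.0 h. What stands is exp(−θ) of the charge, so I reckoned 42.8%.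

Was one number enough? Run back to zero time, the line gave 100% of the charge, and from 15.0 min it predicted 75.5% at 60.0 min, where Tuesday's flask read 75.5%. Wednesday's flask, with 1.50 times the pre-initiator, lost at 0.00498 min⁻¹ between 4.00 min and 10.0 min; that is a coarse reading from a drop of 2.9 percentage points, but it sits close to the first.

Waiting adds 0.424 to θ, so alder gives 28.0%. I gave ash the same figure, since free monomer read 0.5% at 180 min in Tuesday's flask, less than the margin of 2 points. Maple banks 90% of the chains and ends at 41.3%. These three end below 42.8%; elm is a guess, and I expected faster loss from it. I chose none.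

The forecast gave 43% (42.2% to 43.7%), 28.1% after alder, 28.2% after ash and none as best, holding that “Chains simply decay”.

The flask gave 43.5% at 3.0 h, 28.6% after alder, 28.6% after ash and none as best, with a change of −1.5 points for maple.

    monomer in chains → over-reaction product (k = 7.77 × 10⁻⁵ s⁻¹, Ea = 102 kJ mol⁻¹)
    pre-initiator → initiator (k = 0.0164 s⁻¹, Ea = 89.0 kJ mol⁻¹)
    free monomer + living end → monomer in chains + living end, rate k3*[living end]*[free monomer] (k = 25500 M⁻¹ s⁻¹, Ea = 10.0 kJ mol⁻¹)
    free monomer + initiator → living end + monomer in chains (k = 7.54 M⁻¹ s⁻¹, Ea = 46.0 kJ mol⁻¹)
    (constants at 25 °C)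

In this flask at 180 min, monomer in chains stood at 43.5% and over-reaction product at 56.5%. Carrying 43.5% through the decay number of the further 1.5 h gives 28.4%, against 28.6% after alder. The same flask read at 12 h has θ = 3.40, so exp(−θ) is 3.34%, and its monomer in chains stood at 3.51%.

The numbers in the tables stem from a simulated flask for substances that don't exist; noise was put on by code.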